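**Plan**

- Retrosynthetic cuts, in order: C4–O2' of a temporary pterocarpan (returned as C4–H), O1–C2 of the chroman ring, C3–C4 (the only C–C bond joining the two aryl halves), the O2'–CH2 ether with the diazo group, and finally the ring-B C5'–C(Me)2 bond and the ring-A side-chain C–Me bonds.
- Enabling feature: in ring B the 2'-hydroxyl is ortho to C1'. O2' can therefore carry the ring-A benzylic carbon C4 as an ether, which puts the C4–H bonds in a 1,5-relationship to a carbene at C3 on C1'.
- Forward order: ring A is made aromatic from a cyclohexanedione and carried to a benzyl alcohol (steps 1–8); ring B is carried to a 2'-hydroxy arylacetate (steps 9–13); the two are joined at O2' and diazotised (steps 14–15).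
- Ring events: the dihydrofuran ring closes by C–H insertion (C3–C4, step 16), the pyran ring closes through O1–C2 to a cis-pterocarpan (step 19), and the dihydrofuran ring is reopened reductively at C4–O2' (step 20).
- Stereochemistry: C3 is set in the insertion by the chiral dirhodium carboxylate. The cis C4 centre formed at the same time only serves the pterocarpan closure and is erased in the last step.

Key step: step 16

Abbreviations: TBS = tert-butyldimethylsilyl, TES = triethylsilyl, TMS = trimethylsilyl, BSA = N,O-bis(trimethylsilyl)acetamide, DIAD = diisopropyl azodicarboxylate, p-ABSA = 4-acetamidobenzenesulfonyl azide.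

Assumption: Rh2(S-PTTL)4 is taken to give the (2R,3S) enantiomer of 23, by analogy with its behaviour toward simpler benzyl ethers. If the sense of induction proves opposite, the mirror-image catalyst Rh2(R-PTTL)4 is used and nothing else changes.

**Route**

Step 1
Reactants: 1 cyclohexane-1,3-dione; 2 acrylic acid
Product: 4 3,4,7,8-tetrahydro-2H-chromene-2,5(6H)-dione, via keto acid 3 (not isolated)
Conditions: TsOH·H2O (5 mol %), hydroquinone (trace), toluene, reflux, Dean–Stark
Reagents that add atoms: none
Why: Acid-catalysed conjugate addition of the enolised 1,3-dione to acrylic acid should give keto acid 3, which closes to the enol lactone with azeotropic loss of water (tandem Michael addition–enol lactonisation).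

Step 2
Reactants: 4 3,4,7,8-tetrahydro-2H-chromene-2,5(6H)-dione
Product: 5 5-hydroxychroman-2-one
Conditions: 10% Pd/C, diphenyl ether, 200 °C, N2 sweep
Reagents that add atoms: none
Why: Palladium-catalysed dehydrogenation of the cyclohexenone ring followed by tautomerisation should give the phenol (dehydrogenative aromatisation of a cyclohexane-1,3-dione derivative), with the hydrogen carried off by the gas stream.

Step 3
Reactants: 5 5-hydroxychroman-2-one
Product: 6 2-(3-hydroxy-3-methylbutyl)benzene-1,3-diol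
Conditions: MeMgBr (4 equiv), THF, 0 °C → rt; aq. NH4Cl
Reagents that add atoms: methylmagnesium bromide, C[Mg]Br
Why: After deprotonation of the phenol, double Grignard addition to the lactone carbonyl should give the tertiary alcohol and free the second phenol, and the near-neutral work-up avoids acid-induced closure to a 2,2-dimethylchroman.

Step 4
Reactants: 6 2-(3-hydroxy-3-methylbutyl)benzene-1,3-diol
Product: 7 2-(3-hydroxy-3-methylbutyl)-4-iodobenzene-1,3-diol
Conditions: I2 (1.0 equiv), NaHCO3, THF/H2O, 0 °C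
Reagents that add atoms: iodine, II
Why: Electrophilic aromatic iodination of the resorcinol should go to C4, because C2 is blocked and C4/C6 are equivalent and ortho/para to the two hydroxyls, while one equivalent of iodine at 0 °C limits di-iodination.

Step 5
Reactants: 7 2-(3-hydroxy-3-methylbutyl)-4-iodobenzene-1,3-diol
Product: 8 4-[2,6-bis(TBS-oxy)-3-iodophenyl]-2-methylbutan-2-ol
Conditions: TBSCl (2.5 equiv), imidazole, DMF, rt → 40 °C
Reagents that add atoms: tert-butyldimethylsilyl chloride, CC(C)(C)[Si](C)(C)Cl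
Why: Standard silyl chloride/imidazole silylation should cap both phenols, while the tertiary alcohol is inert to TBSCl under these conditions.

Step 6
Reactants: 8 4-[2,6-bis(TBS-oxy)-3-iodophenyl]-2-methylbutan-2-ol
Product: 9 1,3-bis(TBS-oxy)-4-iodo-2-[3-methyl-3-(TES-oxy)butyl]benzene
Conditions: TESOTf, 2,6-lutidine, CH2Cl2, 0 °C
Reagents that add atoms: triethylsilyl trifluoromethanesulfonate, CC[Si](CC)(CC)OS(=O)(=O)C(F)(F)F
Why: Silyl triflate/2,6-lutidine silylation of a tertiary alcohol should mask the O–H that would otherwise consume the Grignard reagent of step 7 and later intercept the rhodium carbene.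

Step 7
Reactants: 9 1,3-bis(TBS-oxy)-4-iodo-2-[3-methyl-3-(TES-oxy)butyl]benzene
Product: 11 2,4-bis(TBS-oxy)-3-[3-methyl-3-(TES-oxy)butyl]benzaldehyde, via arylmagnesium chloride 10 (not isolated)
Conditions: i-PrMgCl·LiCl, THF, −15 → 0 °C; DMF, 0 °C → rt; aq. NH4Cl
Reagents that add atoms: N,N-dimethylformamide, CN(C)C=O
Why: Iodine–magnesium exchange followed by formylation with DMF (Bouveault aldehyde synthesis) should give the aldehyde, and the arylmagnesium species, unlike an aryllithium, should not trigger 1,3-O→C silyl migration from the neighbouring silyl ether.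

Step 8
Reactants: 11 2,4-bis(TBS-oxy)-3-[3-methyl-3-(TES-oxy)butyl]benzaldehyde
Product: 12 {2,4-bis(TBS-oxy)-3-[3-methyl-3-(TES-oxy)butyl]phenyl}methanol
Conditions: i-Bu2AlH, CH2Cl2, −78 °C; aq. KNaC4H4O6 (potassium sodium tartrate)
Reagents that add atoms: none
Why: Hydride reduction of the aldehyde at −78 °C with a cold quench should give the benzyl alcohol while suppressing O→O silyl migration from the ortho silyl ether to the benzylic oxygen.

Step 9
Reactants: 13 2,4-dihydroxyphenylacetic acid
Product: 14 6-hydroxybenzofuran-2(3H)-one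
Conditions: TsOH·H2O (cat.), toluene, reflux, Dean–Stark
Reagents that add atoms: none
Why: Acid-catalysed dehydrative lactonisation of a 2-hydroxyphenylacetic acid should close the five-membered aryl lactone, which ties up O2' and the carboxyl group and leaves only O4' free.

Step 10
Reactants: 14 6-hydroxybenzofuran-2(3H)-one; 15 3-methylbut-2-en-1-ol
Product: 16 6-(3-methylbut-2-enyloxy)benzofuran-2(3H)-one
Conditions: PPh3, DIAD, THF, 0 °C → rt
Reagents that add atoms: none
Why: Mitsunobu etherification of the phenol at the primary allylic carbinol carbon should give the prenyl ether under neutral conditions, which avoids the base-induced enolisation and C-alkylation to which the 2-coumaranone is prone.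

Step 11
Reactants: 16 6-(3-methylbut-2-enyloxy)benzofuran-2(3H)-one
Product: 18 6-hydroxy-5-(2-methylbut-3-en-2-yl)benzofuran-2(3H)-one, via trimethylsilyl ether 17 (not isolated)
Conditions: BSA (2 equiv), N,N-diethylaniline, 185 °C; then 1 M HCl wash
Reagents that add atoms: none
Why: The aromatic Claisen rearrangement ([3,3]-sigmatropic shift) of the aryl prenyl ether should deliver the inverted 1,1-dimethylallyl group to C5 rather than C7, since C7 is flanked by two oxygens and the fused five-membered ring localises double-bond character in C5–C6, while in situ O-silylation by BSA blocks the abnormal Claisen rearrangement and cyclisation of the ortho-allylphenol.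

Step 12
Reactants: 18 6-hydroxy-5-(2-methylbut-3-en-2-yl)benzofuran-2(3H)-one
Product: 19 6-(TBS-oxy)-5-(2-methylbut-3-en-2-yl)benzofuran-2(3H)-one
Conditions: 2,6-lutidine, then TBSOTf, CH2Cl2, −78 → 0 °C
Reagents that add atoms: tert-butyldimethylsilyl trifluoromethanesulfonate, CC(C)(C)[Si](C)(C)OS(=O)(=O)C(F)(F)F
Why: Silyl triflate with a non-nucleophilic base should silylate the hindered phenol without opening the aryl lactone, and the excess base buffers any acid that could add the phenol across the vinyl group.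

Step 13
Reactants: 19 6-(TBS-oxy)-5-(2-methylbut-3-en-2-yl)benzofuran-2(3H)-one
Product: 20 methyl 2-[4-(TBS-oxy)-2-hydroxy-5-(2-methylbut-3-en-2-yl)phenyl]acetate
Conditions: MeOH, Et3N (0.2 equiv), 0 °C → rt
Reagents that add atoms: methanol, CO
Why: Amine-catalysed methanolysis of the reactive aryl ester (transesterification) should release the O2' phenol and the methyl ester, while the hindered O4' silyl ether resists triethylamine in methanol.

Step 14
Reactants: 20 methyl 2-[4-(TBS-oxy)-2-hydroxy-5-(2-methylbut-3-en-2-yl)phenyl]acetate; 12 {2,4-bis(TBS-oxy)-3-[3-methyl-3-(TES-oxy)butyl]phenyl}methanol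
Product: 21 methyl 2-{2-({2,4-bis(TBS-oxy)-3-[3-methyl-3-(TES-oxy)butyl]phenyl}methoxy)-4-(TBS-oxy)-5-(2-methylbut-3-en-2-yl)phenyl}acetate
Conditions: PPh3, DIAD, toluene, 0 °C → rt
Reagents that add atoms: none
Why: In this Mitsunobu etherification the O2' phenol should displace the activated primary benzylic alcohol without added base, which spares the silyl ethers and avoids an ionisation-prone electron-rich benzylic halide.

Step 15
Reactants: 21 the arylacetate from step 14
Product: 22 methyl 2-diazo-2-{2-({2,4-bis(TBS-oxy)-3-[3-methyl-3-(TES-oxy)butyl]phenyl}methoxy)-4-(TBS-oxy)-5-(2-methylbut-3-en-2-yl)phenyl}acetate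
Conditions: p-ABSA, DBU, MeCN (dry), 0 °C → rt
Reagents that add atoms: 4-acetamidobenzenesulfonyl azide, CC(=O)Nc1ccc(cc1)S(=O)(=O)N=[N+]=[N-]
Why: Regitz diazo transfer from the sulfonyl azide to the arylacetate enolate is the standard entry to methyl aryldiazoacetates and should tolerate the ortho-substituted aryl silyl ethers under dry conditions.

Step 16
Reactants: 22 the aryldiazoacetate from step 15
Product: 23 methyl (2R,3S)-2-{2,4-bis(TBS-oxy)-3-[3-methyl-3-(TES-oxy)butyl]phenyl}-6-(TBS-oxy)-5-(2-methylbut-3-en-2-yl)-2,3-dihydrobenzofuran-3-carboxylate (cis)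
Conditions: Rh2(S-PTTL)4 (1 mol %), toluene, −78 → −50 °C
Reagents that add atoms: none
Why: Rh2(S-PTTL)4 (dirhodium tetrakis[N-phthaloyl-(S)-tert-leucinate], divalent rhodium) should expel N2 from the diazo ester to give a donor/acceptor rhodium carbene at C3, which inserts into a benzylic C4–H bond of the O2'–CH2 ether through a concerted, asynchronous three-centre transition state with hydride-transfer character. The closest known reaction type is the dirhodium-carboxylate-catalysed enantioselective intramolecular C–H insertion of methyl 2-(benzyloxy)phenyldiazoacetates to cis-2-aryl-2,3-dihydrobenzofuran-3-carboxylates. The dihydrofuran ring closes by 1,5-insertion, the new C3–C4 bond completing the five-membered ring C3–C1'–C2'–O2'–C4 through a five-membered cyclic transition state. The configuration at C3 is fixed by the chiral carboxylate ligands, which shield one face of the carbene, and C4 is set relative to C3 in the same transition state, in which ring A and the ester are expected to end up cis. The step needs site- and chemoselectivity: the C4–H bonds are the only ones within 1,5-reach and are activated by the ether oxygen and by electron-rich ring A, whereas the vinyl group sits meta to the carbene carbon behind a quaternary centre and cannot be reached for cyclopropanation, and the silyl C–H bonds are unactivated. Low temperature and the absence of base should keep the cis ester from epimerising at C3.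

Step 17
Reactants: 23 the cis ester from step 16
Product: 24 [(2R,3R)-2-{2,4-bis(TBS-oxy)-3-[3-methyl-3-(TES-oxy)butyl]phenyl}-6-(TBS-oxy)-5-(2-methylbut-3-en-2-yl)-2,3-dihydrobenzofuran-3-yl]methanol
Conditions: i-Bu2AlH (2.5 equiv), CH2Cl2, −78 °C; aq. KNaC4H4O6
Reagents that add atoms: none
Why: Ester-to-alcohol reduction at −78 °C without base should leave the epimerisable C3 untouched (the descriptor changes only because the priorities change) and turns the ester carbon into C2 of the future chroman.

Step 18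
Reactants: 24 the primary alcohol from step 17
Product: 25 [(2R,3R)-2-{2,4-bis(TBS-oxy)-3-[3-methyl-3-(TES-oxy)butyl]phenyl}-6-(TBS-oxy)-5-(2-methylbut-3-en-2-yl)-2,3-dihydrobenzofuran-3-yl]methyl methanesulfonate
Conditions: MsCl, Et3N, CH2Cl2, −20 °C
Reagents that add atoms: methanesulfonyl chloride, CS(=O)(=O)Cl
Why: Sulfonylation of the only free hydroxyl (via sulfene) should give the leaving group at C2 for the pyran closure.

Step 19
Reactants: 25 the mesylate from step 18
Product: 27 (6aR,11aR)-4-(3-hydroxy-3-methylbutyl)-8-(2-methylbut-3-en-2-yl)-6a,11a-dihydro-6H-benzofuro[3,2-c]chromene-3,9-diol (cis-pterocarpan), via desilylated mesylate 26 (not isolated)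
Conditions: Bu4NF (5 equiv), THF (0.005 M), 0 °C → rt
Reagents that add atoms: none
Why: Fluoride should cleave the four silyl ethers, and the liberated O1 phenoxide then displaces the mesylate (intramolecular Williamson etherification, 6-exo-tet) to give the cis-fused pterocarpan, because O2' is locked in the dihydrofuran ring, the other phenoxides can only react intermolecularly at this dilution, and C3 is not involved.

Step 20
Reactants: 27 the cis-pterocarpan from step 19
Product: 29 (3R)-3-[2,4-dihydroxy-5-(2-methylbut-3-en-2-yl)phenyl]-8-(3-hydroxy-3-methylbutyl)chroman-7-ol (CNP0420388.1), via quinone methide 28 (not isolated)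
Conditions: NaBH4 (10 equiv), 0.5 M aq. NaOH/THF 1:1, 55 °C, Ar; then 1 M HCl to pH 6 at 0 °C
Reagents that add atoms: none
Why: The C7 phenoxide, para to C4, should expel the O2' aryloxide to give the ring-A para-quinone methide, which borohydride reduces at C4 (reductive cleavage of a phenolic benzyl aryl ether, as in alkaline borohydride treatment of lignin α-aryl ethers), so that C4 becomes CH2 while C3, the vinyl group and the tertiary alcohol are untouched.

**Compound list**

1 | cyclohexane-1,3-dione | O=C1CCCC(=O)C1 | starting material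
2 | acrylic acid | C=CC(=O)O | starting material
3 | 3-(2,6-dioxocyclohexyl)propanoic acid | OC(=O)CCC1C(=O)CCCC1=O | intermediate
4 | 3,4,7,8-tetrahydro-2H-chromene-2,5(6H)-dione | O=C1CCC2=C(O1)CCCC2=O | intermediate
5 | 5-hydroxychroman-2-one | O=C1CCc2c(O)cccc2O1 | intermediate
6 | 2-(3-hydroxy-3-methylbutyl)benzene-1,3-diol | CC(C)(O)CCc1c(O)cccc1O | intermediate
7 | 2-(3-hydroxy-3-methylbutyl)-4-iodobenzene-1,3-diol | CC(C)(O)CCc1c(O)ccc(I)c1O | intermediate
8 | 4-[2,6-bis(TBS-oxy)-3-iodophenyl]-2-methylbutan-2-ol | CC(C)(O)CCc1c(O[Si](C)(C)C(C)(C)C)ccc(I)c1O[Si](C)(C)C(C)(C)C | intermediate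
9 | 1,3-bis(TBS-oxy)-4-iodo-2-[3-methyl-3-(TES-oxy)butyl]benzene | CC(C)(CCc1c(O[Si](C)(C)C(C)(C)C)ccc(I)c1O[Si](C)(C)C(C)(C)C)O[Si](CC)(CC)CC | intermediate
10 | {2,4-bis(TBS-oxy)-3-[3-methyl-3-(TES-oxy)butyl]phenyl}magnesium chloride | CC(C)(CCc1c(O[Si](C)(C)C(C)(C)C)ccc([Mg]Cl)c1O[Si](C)(C)C(C)(C)C)O[Si](CC)(CC)CC | intermediate
11 | 2,4-bis(TBS-oxy)-3-[3-methyl-3-(TES-oxy)butyl]benzaldehyde | CC(C)(CCc1c(O[Si](C)(C)C(C)(C)C)ccc(C=O)c1O[Si](C)(C)C(C)(C)C)O[Si](CC)(CC)CC | intermediate
12 | {2,4-bis(TBS-oxy)-3-[3-methyl-3-(TES-oxy)butyl]phenyl}methanol | CC(C)(CCc1c(O[Si](C)(C)C(C)(C)C)ccc(CO)c1O[Si](C)(C)C(C)(C)C)O[Si](CC)(CC)CC | intermediate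
13 | 2,4-dihydroxyphenylacetic acid | OC(=O)Cc1ccc(O)cc1O | starting material
14 | 6-hydroxybenzofuran-2(3H)-one | O=C1Cc2ccc(O)cc2O1 | intermediate
15 | 3-methylbut-2-en-1-ol | CC(C)=CCO | starting material
16 | 6-(3-methylbut-2-enyloxy)benzofuran-2(3H)-one | CC(C)=CCOc1ccc2CC(=O)Oc2c1 | intermediate
17 | 5-(2-methylbut-3-en-2-yl)-6-(TMS-oxy)benzofuran-2(3H)-one | C=CC(C)(C)c1cc2CC(=O)Oc2cc1O[Si](C)(C)C | intermediate
18 | 6-hydroxy-5-(2-methylbut-3-en-2-yl)benzofuran-2(3H)-one | C=CC(C)(C)c1cc2CC(=O)Oc2cc1O | intermediate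
19 | 6-(TBS-oxy)-5-(2-methylbut-3-en-2-yl)benzofuran-2(3H)-one | C=CC(C)(C)c1cc2CC(=O)Oc2cc1O[Si](C)(C)C(C)(C)C | intermediate
20 | methyl 2-[4-(TBS-oxy)-2-hydroxy-5-(2-methylbut-3-en-2-yl)phenyl]acetate | COC(=O)Cc1cc(C(C)(C)C=C)c(O[Si](C)(C)C(C)(C)C)cc1O | intermediate
21 | methyl 2-{2-({2,4-bis(TBS-oxy)-3-[3-methyl-3-(TES-oxy)butyl]phenyl}methoxy)-4-(TBS-oxy)-5-(2-methylbut-3-en-2-yl)phenyl}acetate | COC(=O)Cc1cc(C(C)(C)C=C)c(O[Si](C)(C)C(C)(C)C)cc1OCc1ccc(O[Si](C)(C)C(C)(C)C)c(CCC(C)(C)O[Si](CC)(CC)CC)c1O[Si](C)(C)C(C)(C)C | intermediate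
22 | methyl 2-diazo-2-{2-({2,4-bis(TBS-oxy)-3-[3-methyl-3-(TES-oxy)butyl]phenyl}methoxy)-4-(TBS-oxy)-5-(2-methylbut-3-en-2-yl)phenyl}acetate | COC(=O)C(=[N+]=[N-])c1cc(C(C)(C)C=C)c(O[Si](C)(C)C(C)(C)C)cc1OCc1ccc(O[Si](C)(C)C(C)(C)C)c(CCC(C)(C)O[Si](CC)(CC)CC)c1O[Si](C)(C)C(C)(C)C | intermediate
23 | methyl (2R,3S)-2-{2,4-bis(TBS-oxy)-3-[3-methyl-3-(TES-oxy)butyl]phenyl}-6-(TBS-oxy)-5-(2-methylbut-3-en-2-yl)-2,3-dihydrobenzofuran-3-carboxylate | COC(=O)[C@@H]1[C@H](c2ccc(O[Si](C)(C)C(C)(C)C)c(CCC(C)(C)O[Si](CC)(CC)CC)c2O[Si](C)(C)C(C)(C)C)Oc2cc(O[Si](C)(C)C(C)(C)C)c(C(C)(C)C=C)cc12 | intermediate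
24 | [(2R,3R)-2-{2,4-bis(TBS-oxy)-3-[3-methyl-3-(TES-oxy)butyl]phenyl}-6-(TBS-oxy)-5-(2-methylbut-3-en-2-yl)-2,3-dihydrobenzofuran-3-yl]methanol | OC[C@@H]1[C@H](c2ccc(O[Si](C)(C)C(C)(C)C)c(CCC(C)(C)O[Si](CC)(CC)CC)c2O[Si](C)(C)C(C)(C)C)Oc2cc(O[Si](C)(C)C(C)(C)C)c(C(C)(C)C=C)cc12 | intermediate
25 | methanesulfonate of 24 | CS(=O)(=O)OC[C@@H]1[C@H](c2ccc(O[Si](C)(C)C(C)(C)C)c(CCC(C)(C)O[Si](CC)(CC)CC)c2O[Si](C)(C)C(C)(C)C)Oc2cc(O[Si](C)(C)C(C)(C)C)c(C(C)(C)C=C)cc12 | intermediate
26 | [(2R,3R)-2-[2,4-dihydroxy-3-(3-hydroxy-3-methylbutyl)phenyl]-6-hydroxy-5-(2-methylbut-3-en-2-yl)-2,3-dihydrobenzofuran-3-yl]methyl methanesulfonate | CS(=O)(=O)OC[C@@H]1[C@H](c2ccc(O)c(CCC(C)(C)O)c2O)Oc2cc(O)c(C(C)(C)C=C)cc12 | intermediate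
27 | (6aR,11aR)-4-(3-hydroxy-3-methylbutyl)-8-(2-methylbut-3-en-2-yl)-6a,11a-dihydro-6H-benzofuro[3,2-c]chromene-3,9-diol | C=CC(C)(C)c1cc2c(cc1O)O[C@H]1c3ccc(O)c(CCC(C)(C)O)c3OC[C@@H]21 | intermediate
28 | (3R)-3-[2,4-dihydroxy-5-(2-methylbut-3-en-2-yl)phenyl]-8-(3-hydroxy-3-methylbutyl)-2H-chromen-7(3H)-one (ring-A para-quinone methide) | C=CC(C)(C)c1cc([C@@H]2COC3=C(CCC(C)(C)O)C(=O)C=CC3=C2)c(O)cc1O | intermediate
29 | (3R)-3-[2,4-dihydroxy-5-(2-methylbut-3-en-2-yl)phenyl]-8-(3-hydroxy-3-methylbutyl)chroman-7-ol | C=CC(C)(C)c1cc([C@@H]2COc3c(ccc(O)c3CCC(C)(C)O)C2)c(O)cc1O | target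

**Step count and risks**

Total step count: 20.
Longest linear sequence: 15 steps (steps 1–8, then 14–20); the ring-B branch is steps 9–13.

Steps most likely to fail:

1. Step 20. The quinone methide may lose the C3 proton (tautomerisation to the achiral isoflav-3-ene) faster than it takes up hydride, or the ring may open only at temperatures where this erosion of the C3 configuration sets in. The fallback sets out from 27 and captures the quinone methide with a soft sulfur nucleophile under weakly basic conditions (PhSH in excess, Et3N, EtOH, 50 °C). This should give the (3R)-4-(phenylsulfanyl)isoflavan F1 as a mixture of C4 epimers. The C–S bond is then removed by radical reduction (Bu3SnH, AIBN, toluene, 90 °C), which returns to the route at 29.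

2. Step 19. The dihydrofuran ring may open through the ring-A quinone methide before O1 has closed, which would let the freed O2' attack C2 and form the wrong five-membered ether. Base-induced elimination of the mesylate or intermolecular etherification may also compete. The fallback sets out from 24, so the mesylate is not made. All silyl groups are removed without generating phenoxides (HF·pyridine buffered with extra pyridine, THF, 0 °C → rt) to give the pentaol (2R,3R)-2-[2,4-dihydroxy-3-(3-hydroxy-3-methylbutyl)phenyl]-3-(hydroxymethyl)-5-(2-methylbut-3-en-2-yl)-2,3-dihydrobenzofuran-6-ol F2. The pyran ring is then closed by intramolecular Mitsunobu etherification (PPh3, DIAD, THF, high dilution), in which only the O1 phenol can reach the activated primary carbon in a six-membered transition state. The route is rejoined at 27.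

3. Step 16. The bulky silyl ether ortho to the inserting C–H bonds may cause poor facial selectivity at the carbene or loss of cis control. The fallback sets out from 22 and runs the insertion with the achiral, bulky catalyst Rh2(O2CCPh3)4 (dirhodium tetrakis(triphenylacetate), divalent rhodium) in CH2Cl2, which should give the racemic cis ester F3. Reduction with i-Bu2AlH at −78 °C gives the racemic cis alcohol F4. This is resolved by preparative HPLC on an amylose tris(3,5-dimethylphenylcarbamate) stationary phase, and the (2R,3R) enantiomer is 24, where the route resumes. Absolute configuration then comes from resolution instead of catalyst control.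

Further compounds
F1 | step 20 | (3R)-3-[2,4-dihydroxy-5-(2-methylbut-3-en-2-yl)phenyl]-8-(3-hydroxy-3-methylbutyl)-4-(phenylsulfanyl)chroman-7-ol (C4 epimers) | C=CC(C)(C)c1cc([C@@H]2COc3c(ccc(O)c3CCC(C)(C)O)C2Sc2ccccc2)c(O)cc1O
F2 | step 19 | (2R,3R)-2-[2,4-dihydroxy-3-(3-hydroxy-3-methylbutyl)phenyl]-3-(hydroxymethyl)-5-(2-methylbut-3-en-2-yl)-2,3-dihydrobenzofuran-6-ol | OC[C@@H]1[C@H](c2ccc(O)c(CCC(C)(C)O)c2O)Oc2cc(O)c(C(C)(C)C=C)cc12
F3 | step 16 | racemic cis ester (23 with its mirror image, 1:1) | COC(=O)[C@@H]1[C@H](c2ccc(O[Si](C)(C)C(C)(C)C)c(CCC(C)(C)O[Si](CC)(CC)CC)c2O[Si](C)(C)C(C)(C)C)Oc2cc(O[Si](C)(C)C(C)(C)C)c(C(C)(C)C=C)cc12.COC(=O)[C@H]1[C@@H](c2ccc(O[Si](C)(C)C(C)(C)C)c(CCC(C)(C)O[Si](CC)(CC)CC)c2O[Si](C)(C)C(C)(C)C)Oc2cc(O[Si](C)(C)C(C)(C)C)c(C(C)(C)C=C)cc12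
F4 | step 16 | racemic cis alcohol (24 with its mirror image, 1:1) | OC[C@@H]1[C@H](c2ccc(O[Si](C)(C)C(C)(C)C)c(CCC(C)(C)O[Si](CC)(CC)CC)c2O[Si](C)(C)C(C)(C)C)Oc2cc(O[Si](C)(C)C(C)(C)C)c(C(C)(C)C=C)cc12.OC[C@H]1[C@@H](c2ccc(O[Si](C)(C)C(C)(C)C)c(CCC(C)(C)O[Si](CC)(CC)CC)c2O[Si](C)(C)C(C)(C)C)Oc2cc(O[Si](C)(C)C(C)(C)C)c(C(C)(C)C=C)cc12
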